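The data stem from a simulated flask for substances that don't exist, and the scatter is random.

In a one-step world, substrate and partner go straight to target and isomer of the product at a fixed split, so r, the share of isomer in isomer plus target, stands at one value from start to end.

all flasks: substrate 0.50 M
- cedar: partner 1.8 equiv; capture agent 0.013 M; run made earlier
- larch: partner 1.8 equiv; capture agent 0.050 M; run made earlier
- flask: partner 1.80 equiv; capture agent 0.0250 M; time 1.5 h

| run | time / min | isomer of the product / % | target / % |
|---|---|---|---|
| cedar | 12.0 | 10 | 18 |
| cedar | 25.0 | 16 | 29 |
| cedar | 40.0 | 24 | 36 |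
| cedar | 50.0 | 25 | 37 |
| cedar | 60.0 | 26 | 41 |
| cedar | 80.0 | 32 | 44 |
| larch | 5.00 | 6 | 9 |
| larch | 15.0 | 13 | 19 |
| larch | 25.0 | 15 | 27 |
| larch | 40.0 | 22 | 33 |
| larch | 60.0 | 26 | 37 |
| larch | 80.0 | 29 | 40 |

(standard deviation of a reading: 1.5 percentage points)

1. share of isomer of the product in isomer of the product plus target at 50 s
2. share of isomer of the product in isomer of the product plus target at 1.5 h
3. which of isomer of the product and target there is more of at 1.5 h



At the last readings, 80.0 min, r reads 42.1 % in cedar with 0.013 M of capture agent and 42.0 % in larch with 0.050 M, and this flask's 0.0250 M lies between them. So I freeze the late share L, the isomer's part of those last readings pooled, 42.1 %. The one-step extreme puts r at L at both asked times. The opposite extreme has isomer forming behind a delay, so r starts at zero and climbs to L. I expect the real flask between them: larch already reads 40.0 % at 5.00 min, but 50 s comes before any reading, so I bracket the early share and take the midpoint, 21.0 %, as an estimate with a wide margin. At 1.5 h I take L, and target leads, since L is less than even.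

The forecast gives 38 % early, 42 % late and target ahead, saying “the share is an extrapolation”; we agree late and differ early, where mine is 21.0 %.

The flask gives 21.1 % at 50 s and 41.1 % at 1.5 h, with target at 42.5 % against isomer at 29.6 %.

    open intermediate ⇌ target (K = 3.20, k = 1.58 min⁻¹)
    open intermediate + capture agent → trapped intermediate (k = 0.333 M⁻¹ min⁻¹)
    substrate + partner → open intermediate + released group (k = 0.0434 M⁻¹ min⁻¹)
    open intermediate ⇌ isomer of the product (K = 2.25, k = 0.384 min⁻¹)

The relaxation half-life of open intermediate and isomer by that step alone, 1.25 min, is longer than the 0.334 min of open intermediate and target by theirs, and it is short against 1.5 h; the usual term for such an end is thermodynamic rather than kinetic control. The neighbour flask has 0.720 equiv of partner and ends with 48.0 % of substrate still there. For it I carry over L, 42.1 %, and the midpoint, 21.0 %. Its share at 1.5 h is 40.9 %, and at 50 s it is 21.1 %.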